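Late in this flask I expect a balance, not a rate, to give the answer, so I reckon from the end backwards.

in all of them: gas phase 15 mM (held)

| flask | solid substrate | protic impurity | remark | time |
|---|---|---|---|---|
| epsilon | 0.10 M | 0.020 M | the very flask that is asked about, followed so far |  |
| beta | 0.20 M | 0.020 M | run made earlier |  |
| flask | 0.10 M | 0.0200 M |  | 30 h |

- epsilon (time / h: target / %): 0.417: 0; 1.33: 5; 2.50: 11; 4.00: 18
- beta (time / h: target / %): 4.00: 9; 10.0: 29; 20.0: 48; 30.0: 63

(each reading ± 2 percentage points)

- a species is counted by the solid substrate in it: one side product counts as two
- given per volume of solution although it is solid: solid substrate
- at the start none of the gas is dissolved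
- the numbers in the tables scatter with a standard deviation of 2 percentage points
- candidate steps: starting material + protic impurity -> quenched substrate; starting material + target -> side product; starting material + dissolved gas -> target; gas phase <-> dissolved gas; solid substrate <-> starting material
- at the start none of the solid substrate is in solution

1. the target standing at 30 h, as a percentage of the solid substrate charged
2. concentration of dissolved gas in solution at 8.0 h, in percent of saturation
3. the change that raises the amount of target at 30 h, in percent of the solid substrate charged most ("none" if none brings more than 2 percentage points) (spring / midnight / noon / dawn / none)
4. amount of target at 30 h, in percent of the solid substrate charged, after noon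

- spring: doubling the dissolution coefficient of the solid substrate, all else as stated
- midnight: doubling the transfer coefficient of the gas phase, all else as stated
- noon: doubling the saturation concentration of gas phase, all else as stated
- dawn: doubling the solubility of the solid substrate, all else as stated

The epsilon readings from 1.33 h to 4.00 h give a delivery rate of target of 4.87 mM h⁻¹, a reading that carries their scatter. Each protic impurity can remove one starting material, so I charge a toll of 20.0% of the solid substrate, and I assume the whole toll is paid. My bound from above for the flask is then 80.0%. I define the finishing time 16.4 h as the charge less the toll, divided by the delivery rate. In the flask it is shorter than 30 h, so I treat solid substrate as the limiting reagent and the balance, not the clock, as what gives the answer.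

The bound from below comes from side product. I take its rate as proportional to [target] at equal [starting material], and with [target] rising in a straight line, its time integral is a triangle. In beta at 30.0 h, the target reading and the toll, assumed paid in full, leave 54.0 mM unaccounted for, which I take, with the scatter of that reading, as the most side product holds there. Scaling by the two triangles gives the flask an estimated loss of at most 18.8%, so my bracket runs from 61.2% to 80.0%.

The forecast gives 66% target, inside that bracket, with 70% of saturation, noon as the best change and 73% after it, and it reasons that “The solid runs out near 17 h”.

The flask gives 70.0% target at 30 h. Its dissolved gas stands at 26.6% of saturation at 8.0 h. The best change is noon, worth 7.1 percentage points, which brings the target to 77.2%.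

    starting material + protic impurity → quenched substrate (k = 0.00250 M⁻¹ s⁻¹)
    starting material + target → side product (k = 1.10 × 10⁻⁴ M⁻¹ s⁻¹)
    starting material + dissolved gas → target (k = 0.0110 M⁻¹ s⁻¹)
    gas phase ⇌ dissolved gas, rate k4*(csat - [dissolved gas]) (kL = 1.50 × 10⁻⁴ s⁻¹)
    solid substrate ⇌ starting material, rate k5*(cs5 - [starting material]) while solid is left; crystals form when [starting material] > cs5 (solubility = 0.0540 M, k = 2.20 × 10⁻⁴ s⁻¹)

The flask's side product at 30 h is 10.4%, less than my bound. Well past the finishing time of 16.4 h, the target reads 70.0% at 60.0 h, and a run ten times as long changes nothing. For the neighbour with 0.25 M of solid substrate, the finishing time is 47.2 h, longer than 30 h, so I reckon by the clock and get 58.4% target. The computed neighbour gives 56.2%, with 6.9% of its solid substrate charge still there, solid or dissolved.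

All runs come from a simulation on assumed constants, noise included.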